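In a one-step world J goes to Z and nothing else, there is no E to ratio against, and the tally of J consumed per mole of Q charged reaches 50.0 if J is used up; the flask has a second product, so I count both products that way.

- south: J 0.20 M; Q 2 mol%; the very flask that is asked about, followed so far
- flask: J 0.20 M; Q 2 mol%; time 50 min

south run (percent of the J charged)

| time / min | Z / % | E / % |
|---|---|---|
| 5.00 | 18 | 0 |
| 10.0 | 29 | 3 |
| 15.0 | 37 | 5 |
| 20.0 | 41 | 5 |

(standard deviation of a reading: 2 percentage points)

- the earlier runs were read with a standard deviation of 2 percentage points
- a reading or a percentage of Z counts all its forms, free or not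

1. ratio of Z to E at 12 s
2. ratio of Z to E at 50 min
3. which of Z and E there is more of at 50 min

How far does the tally get in this flask? A first-order line through the readings of Z plus E at 20.0 min gives 0.0308 min⁻¹, which puts it at 39.3 by 50 min. How much of that is E? I use E's turnover number, the moles of E per mole of Q charged, read at 20.0 min as 2.50. Does it keep growing? E reads 5% and 5% at the last two readings, so I hold the count there, and Z to E at 50 min comes to 14.7, which puts Z ahead. For 12 s I give no number, since the earliest reading stands at 5.00 min, where E reads 0% with a scatter of 2 percentage points.

The forecast says 12 (6 to 300) at 12 s, 6.5 (2.5 to 11) at 50 min, and Z ahead, holding that “the early ratio is skewed high and the late ratio skewed low”; my ratio for 50 min lies above its range.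

The flask gives 10.5 at 12 s and 11.9 at 50 min, with Z, its crystals L counted in, ahead at 70.4% against 5.89%, so the late ratio lies below mine and above the forecast's. In this flask E peaks at 7.11% at 27.8 min and stands at 5.89% at 50.0 min, where its turnover number is 2.95 against the 2.50 I held.

    Z + Q ⇌ E + Q, rate k1*[Q]*[Z] forward; the back reaction follows from the equilibrium constant (K = 0.610, k = 4.13 M⁻¹ min⁻¹)
    L ⇌ Z, rate k2*(cs2 - [Z]) while solid is left; crystals form when [Z] > cs2 (solubility = 3.00 mM, k = 0.172 min⁻¹)
    E ⇌ J (k = 0.0235 min⁻¹)
    J ⇌ Z (K = 0.376, k = 0.0581 min⁻¹)

In a second flask with c_J at 0.050 M, at the same loading and time, holding the count of 2.50 and the same first-order tally gives 14.7 again. The computed ratio in that flask is 7.98, with E at 7.61%, a turnover number of 3.81.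

The earlier runs and the new flask were computed with made-up constants; noise was put on by code.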